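Start from a one-step world, where electrophile and nucleophile react and free base stands by. The runs disagree: at 120 min, Wednesday's flask, with 1.7 equiv of free base, keeps 31.3% of its electrophile, and Thursday's flask, with 1.9 equiv, keeps 26.9%.

in all of them: electrophile 0.20 M

| flask | free base | protonated nucleophile | remark | time |
|---|---|---|---|---|
| Wednesday's | 1.7 equiv | 1.5 equiv | run made earlier |  |
| Thursday's | 1.9 equiv | 1.5 equiv | run made earlier |  |
| winter | 2.00 equiv | 1.50 equiv |  | 3.0 h |
| autumn | 2.60 equiv | 1.50 equiv |  | 3.0 h |

| run | time / min | electrophile / % | target / % |
|---|---|---|---|
| Wednesday's | 10.0 | 73.5 | 21.7 |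
| Wednesday's | 25.0 | 54.7 | 32.6 |
| Wednesday's | 50.0 | 41.1 | 41.1 |
| Wednesday's | 120 | 31.3 | 49.1 |
| Thursday's | 10.0 | 70.1 | 22.1 |
| Thursday's | 25.0 | 53.0 | 33.7 |
| Thursday's | 50.0 | 38.3 | 44.3 |
| Thursday's | 120 | 26.9 | 52.4 |

(standard deviation of a reading: 1 percentage point)



* part of the electrophile that has reacted at the end, winter
* part of the electrophile that has reacted at the end, autumn
* what raising the equivalents of free base from its lowest to its highest value here does to the part of the electrophile that has reacted (changes below 5 percentage points count as none) (no change / it falls / it rises)

First ask what the base pays for. Suppose the protonated nucleophile gives its proton to free base before it reacts, and each reaction sets acid free for further base to take: that is two equivalents of base per electrophile. Half the base charged, 1.30 for autumn, is then, on this supposition, the most electrophile the base can pay for; call it the base ceiling, c.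

Next ask how much of c is used by the last reading. Divide the part reacted by c: Wednesday's flask, with c = 0.850, gives 0.808, and Thursday's flask, with c = 0.950, gives 0.769. Extend this line, rough as two scattered readings make it: winter, with c = 1.00, reaches 0.750, and autumn reaches 0.634.

Then ask what the remaining 60.0 min adds. Take Thursday's last interval as the pace, which multiplies the electrophile left by 0.739. My reckoning gives 81.5% reacted in winter and 87.0% in autumn.

The forecast says 81% for winter and 93% for autumn, and of the part reacted, as free base goes up: it rises. Its ground is this: “More base therefore raises the ceiling”. Its autumn is higher than mine.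

The flasks give 79.4% for winter and 87.5% for autumn; of the part reacted, from the lowest free base to the highest: it rises, by 8 percentage points.

    acid set free + free base ⇌ salt of the base, settled at all times (K = 12000 L mol⁻¹)
    electrophile + nucleophile → acid set free + target (k = 0.00440 L mol⁻¹ s⁻¹)
    target ⇌ isomer of the product (K = 0.380, k = 0.00360 s⁻¹)
    free base ⇌ dormant form (K = 1.50, k = 1.30 × 10⁻⁴ s⁻¹)
    nucleophile + acid set free ⇌ protonated nucleophile, settled at all times (K = 12000 L mol⁻¹)

Neither flask has come to rest at 3.0 h. After 30.0 h, winter, whose ceiling stands at 1.00, has reacted 95.8%, with 1.83% of its free base still free. Autumn, with its ceiling of 1.30, has reacted 99.9% and keeps 8.56% of its free base free.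

Take the neighbour like autumn but with 0.650 equiv of free base: its ceiling is 0.325, so look for free base as the limiting reagent and for about 32.5% reacted. That flask reacts 35.2%, more than its c, with 0.52% of its free base left, so c is an estimate there, not a bound.

The readings were generated by integration with made-up constants.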